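**Retrosynthetic overview**

1. The strategy rests on the 1,5-relationship between the Z C2=C3 double bond and the C8 oxygen on the ten-membered carbocycle (C1–C10). A C3–C8 bond splits it into ring A (C3–C8, holding C4=C5) and ring B (C8, C9, C10, C1, C2, C3), so the medium ring is unveiled from cis-decalin 26 (C8–OH, C2–OMs) by Wharton fragmentation.
2. Decalin: ring B is built on a preformed ring A by a catalytic asymmetric Diels–Alder reaction of silyloxydiene 2 with benzoquinone monoketal 3 (bonds C2–C3 and C8–C9). Convex-face steps then add the C8 hydroxyl, the C1/C10 diol, C6–O/H-7 (hydroboration of C6=C7) and the C4 methyl (enol triflate coupling).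
3. After ring expansion: C8 ketone reduction, esterification with (2S,3R)-epoxy acid 33 (Sharpless epoxidation of tiglyl alcohol), oxidative closure of the 12,6-lactone, α-methylenation, and C1/C10 diol → trans-epoxide with inversion at C1.
4. Ring order: ring A (present in 3) → ring B (step 2) → ten-membered ring (step 19) → γ-lactone (step 26) → oxirane (step 29).

Key step: step 19

**Remarks**

- Numbering and faces: ring carbons carry the numbers they have in the ten-membered ring of the target (C1–C10; C11/C12 = side chain on C7; C13 = exocyclic methylene). In the decalins, α is the face of the ring-fusion hydrogen H-3 and β the opposite face.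
- Assumption: the (S)-prolinol-derived oxazaborolidinium catalyst is taken to give the enantiomer of adduct 4 drawn; if its sense of induction on this dienophile is the opposite, the (R)-catalyst is used in step 2 and nothing else changes.

**Route**

Step 1
Reactants: 1 3-methylbut-2-enal
Product: 2 (E)-triethyl[(3-methylbuta-1,3-dien-1-yl)oxy]silane
Conditions: Et3SiOTf, Et3N, Et2O, 0 °C to rt
Reagents that add atoms: triethylsilyl trifluoromethanesulfonate, CC[Si](CC)(CC)OS(=O)(=O)C(F)(F)F
Why: O-silylation of the enal and γ-deprotonation of the silyloxocarbenium ion by the amine should give the (E)-dienol silyl ether (silyl dienol ether formation).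

Step 2
Reactants: 2 (E)-triethyl[(3-methylbuta-1,3-dien-1-yl)oxy]silane; 3 4,4-dimethoxycyclohexa-2,5-dien-1-one
Product: 4 cis-fused Diels–Alder adduct (C4 ketone; C5=C6; C7 dimethyl ketal; C1=C10; 2β-OSiEt3; H-3 and H-8 α)
Conditions: (S)-3,3-diphenyl-1-(o-tolyl)tetrahydro-1H,3H-pyrrolo[1,2-c][1,3,2]oxazaborole (20 mol %), HNTf2 (18 mol %), CH2Cl2, −78 to −40 °C
Reagents that add atoms: none
Why: Chiral oxazaborolidinium-catalysed Diels–Alder reaction in which the C4 carbonyl sends the oxygenated diene terminus (C2) to C3 and the CH2 terminus (C9) to C8, endo approach places the C2 silyloxy group trans to H-3, suprafacial addition gives the cis fusion, and the catalyst selects one of the two enantiotopic faces of an enone double bond and so fixes C2, C3 and C8 absolutely.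

Step 3
Reactants: 4 cis-fused Diels–Alder adduct
Product: 6 4β-hydroxy-Δ5-en-7-one, via allylic alcohol ketal 5 (not isolated)
Conditions: NaBH4, CeCl3·7H2O, MeOH, −78 °C; then aq. oxalic acid, THF, 0 °C
Reagents that add atoms: water, O
Why: Luche 1,2-reduction of the enone from the convex α face, then mild hydrolysis of the now allylic dimethyl ketal, should move the enone to C7(=O)–C6=C5, where C8–H is the only α′ hydrogen; the C4 carbinol is only a mask for the later C4 ketone, so its configuration does not matter.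

Step 4
Reactants: 6 4β-hydroxy-Δ5-en-7-one
Product: 7 4β-pivalate
Conditions: t-BuCOCl, pyridine, DMAP (cat.), CH2Cl2, 0 °C to rt
Reagents that add atoms: pivaloyl chloride, CC(C)(C)C(=O)Cl
Why: Acylation of the secondary allylic alcohol gives an ester without α hydrogens that should survive the amide bases, hydride and borane steps ahead.

Step 5
Reactants: 7 4β-pivalate
Product: 9 8α-hydroxy enone, via potassium enolate 8 (not isolated)
Conditions: KN(SiMe3)2, THF, −78 °C; then 2-(phenylsulfonyl)-3-phenyloxaziridine, −78 °C; NH4Cl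
Reagents that add atoms: 2-(phenylsulfonyl)-3-phenyloxaziridine, O=S(=O)(c1ccccc1)N1OC1c1ccccc1
Why: Kinetic α′-deprotonation (C8–H) and Davis enolate hydroxylation; the oxidant should approach the α face that carries only H-3, opposite the β C2-silyloxy and C4-pivaloyloxy groups, so the cis ring fusion is kept and C8 is set.

Step 6
Reactants: 9 8α-hydroxy enone
Product: 10 1α,8α,10α-triol
Conditions: OsO4 (2 mol %), N-methylmorpholine N-oxide, acetone/H2O, 0 °C to rt
Reagents that add atoms: osmium tetroxide (oxygen carrier), O=[Os](=O)(=O)=O; N-methylmorpholine N-oxide (oxygen source), C[N+]1([O-])CCOCC1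
Why: Upjohn cis-dihydroxylation picks the electron-rich trisubstituted C1=C10 over the enone alkene and should occur anti to the allylic C2 silyl ether on the convex α face, setting C1 and C10.

Step 7
Reactants: 10 1α,8α,10α-triol
Product: 11 1,10-acetonide
Conditions: Me2C(OMe)2, PPTS (cat.), acetone, rt
Reagents that add atoms: 2,2-dimethoxypropane, COC(C)(C)OC
Why: Acid-catalysed transacetalisation takes the cis-vicinal C1/C10 diol as the five-membered dioxolane and leaves the tertiary C8 hydroxyl free.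

Step 8
Reactants: 11 1,10-acetonide
Product: 12 8-O-trimethylsilyl ether
Conditions: N-(trimethylsilyl)imidazole, CH2Cl2, rt
Reagents that add atoms: N-(trimethylsilyl)imidazole, C[Si](C)(C)n1ccnc1
Why: Neutral silylation of the tertiary α-ketol hydroxyl removes the acidic proton before the enolate chemistry of step 9.

Step 9
Reactants: 12 8-O-trimethylsilyl ether
Product: 14 C7 enol triflate (C6=C7), via lithium enolate 13 (not isolated)
Conditions: LiBH(s-Bu)3, THF, −78 °C; then PhNTf2, −78 to 0 °C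
Reagents that add atoms: N-phenylbis(trifluoromethanesulfonimide), O=S(=O)(N(c1ccccc1)S(=O)(=O)C(F)(F)F)C(F)(F)F
Why: Conjugate hydride reduction of the β-unsubstituted cyclohexenone gives the regiodefined C6=C7 enolate (C8 is quaternary), which is O-triflated in situ.

Step 10
Reactants: 14 C7 enol triflate
Product: 15 7-vinyl-Δ6 diene
Conditions: Bu3SnCH=CH2, Pd(PPh3)4 (5 mol %), LiCl, THF, 65 °C
Reagents that add atoms: tributyl(vinyl)stannane, C=C[Sn](CCCC)(CCCC)CCCC
Why: Stille coupling of the enol triflate installs C11 and C12 as a vinyl group on C7.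

Step 11
Reactants: 15 7-vinyl-Δ6 diene
Product: 18 6α,12-diol (H-7 α), via homoallylic 9-BBN borane 16 (not isolated), via bis-borane 17 (not isolated)
Conditions: 9-BBN-H, THF, 0 °C to rt; then BH3·SMe2, 0 °C to rt; then aq. NaOH, H2O2, 0 °C
Reagents that add atoms: hydrogen peroxide, OO
Why: Two-stage Brown hydroboration–oxidation: 9-BBN takes the terminal vinyl carbon (C12), then borane adds syn to the trisubstituted C6=C7 with boron on C6 from the convex α face (the β face is shielded by the pseudo-axial C8–C9 bond and the C4 pivalate), so oxidation with retention should give C6–OH α, H-7 α and the side chain β.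

Step 12
Reactants: 18 6α,12-diol
Product: 19 6,12-bis(tert-butyldimethylsilyl) ether
Conditions: t-BuMe2SiOTf, 2,6-lutidine, CH2Cl2, −78 to 0 °C
Reagents that add atoms: tert-butyldimethylsilyl trifluoromethanesulfonate, CC(C)(C)[Si](C)(C)OS(=O)(=O)C(F)(F)F
Why: Silylation of the primary and the hindered secondary alcohol with the silyl triflate.

Step 13
Reactants: 19 6,12-bis(tert-butyldimethylsilyl) ether
Product: 20 4β-alcohol
Conditions: iBu2AlH, CH2Cl2, −78 to −40 °C; Rochelle salt
Reagents that add atoms: none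
Why: Reductive cleavage of the pivalate leaves all silyl ethers and the acetonide untouched.

Step 14
Reactants: 20 4β-alcohol
Product: 21 C4 ketone
Conditions: Dess–Martin periodinane, NaHCO3, CH2Cl2, 0 °C to rt
Reagents that add atoms: none
Why: Buffered Dess–Martin oxidation returns the C4 ketone without enolising this tris(β-silyloxy) ketone.

Step 15
Reactants: 21 C4 ketone
Product: 23 C4 enol triflate (C4=C5), via potassium enolate 22 (not isolated)
Conditions: KN(SiMe3)2, THF, −78 °C; then PhNTf2, −78 °C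
Reagents that add atoms: N-phenylbis(trifluoromethanesulfonimide), O=S(=O)(N(c1ccccc1)S(=O)(=O)C(F)(F)F)C(F)(F)F
Why: Kinetic deprotonation should take the C5 methylene and not the hindered ring-fusion C3–H, and O-triflation at −78 °C should outrun β-elimination of the C6 silyloxy group.

Step 16
Reactants: 23 C4 enol triflate
Product: 24 4-methyl-Δ4 decalin
Conditions: MeZnCl, Pd(PPh3)4 (5 mol %), THF, 50 °C
Reagents that add atoms: methylzinc chloride, C[Zn]Cl
Why: Negishi coupling of the enol triflate places the C4 methyl on the C4=C5 double bond, which is Z in the later ring because it is a cyclohexene bond.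

Step 17
Reactants: 24 4-methyl-Δ4 decalin
Product: 25 2β,8α-diol
Conditions: HF·pyridine, pyridine, THF, 0 °C
Reagents that add atoms: none
Why: Buffered HF·pyridine should cleave the secondary triethylsilyl and the tertiary trimethylsilyl ethers well before the tert-butyldimethylsilyl ethers and without touching the acetonide.

Step 18
Reactants: 25 2β,8α-diol
Product: 26 cis-decalin precursor (1S,2R,3S,6R,7S,8R,10R): C8–OH; C2–OMs; C1/C10 acetonide; C4=C5; 6-OTBS; 7-CH2CH2OTBS
Conditions: MsCl, Et3N, CH2Cl2, −10 °C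
Reagents that add atoms: methanesulfonyl chloride, CS(=O)(=O)Cl
Why: Sulfene mesylation takes the secondary C2 hydroxyl only; the tertiary C8 hydroxyl does not react.

Step 19
Reactants: 26 cis-decalin precursor
Product: 28 (2Z,4Z)-cyclodeca-2,4-dien-8-one (1S,6R,7S,10R; C1/C10 acetonide; 6-OTBS; 7-CH2CH2OTBS), via potassium alkoxide 27 (not isolated)
Conditions: KOtBu, THF, −20 to 0 °C, short time; pH 7 buffer
Reagents that add atoms: none
Why: Deprotonation of the tertiary C8 hydroxyl gives alkoxide 27, in which an oxygen lone pair, the C3–C8 σ bond and the C2–OMs bond are anti-periplanar, so the C3–C8 bond breaks while C8=O and C2=C3 form in one concerted step; the closest known reaction type is the Wharton (Grob) fragmentation of a cyclic 1,3-diol monosulfonate. The ten-membered ring is not closed by bond formation but appears by cleavage of the bond shared by rings A and B, so no cyclisation entropy or transannular approach is involved. No new stereocentre is formed: C1, C6, C7 and C10 are untouched and C2, C3 and C8 become sp2. The step needs Z geometry at C2=C3 and fragmentation in preference to E2 elimination or oxetane formation: in the only low-energy chair of ring B (C10-Me, C1–O and C2–OMs equatorial) the C3–C4 bond is axial and gauche to C1 across C2–C3, which maps onto a cis alkene, and the equatorial mesylate has no anti-periplanar hydrogen, so E2 is closed stereoelectronically. C4=C5 stays Z because it was a cyclohexene double bond. Low temperature, short reaction time and a buffered quench limit C7 epimerisation and β-elimination of the C6 silyloxy group in the product, which is reduced at once in step 20.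

Step 20
Reactants: 28 (2Z,4Z)-cyclodeca-2,4-dien-8-one
Product: 29 8R alcohol (1S,6R,7R,8R,10R)
Conditions: LiBH(s-Bu)3, THF, −78 °C
Reagents that add atoms: none
Why: Non-chelating bulky hydride reduction in which Felkin–Anh attack anti to the C6 branch on C7, reinforced by 1,3-anti induction from the β-silyloxy group, should give the 8R carbinol (O-8 anti to C11 and to O-6 along C9–C6).

Step 21
Reactants: 30 tiglic acid
Product: 31 (E)-2-methylbut-2-en-1-ol
Conditions: LiAlH4, Et2O, 0 °C to rt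
Reagents that add atoms: none
Why: 1,2-Reduction of the α,β-unsaturated acid to the allylic alcohol with retention of the E geometry.

Step 22
Reactants: 31 (E)-2-methylbut-2-en-1-ol
Product: 32 [(2R,3R)-2,3-dimethyloxiran-2-yl]methanol
Conditions: Ti(OiPr)4 (10 mol %), D-(−)-diisopropyl tartrate (12 mol %), t-BuOOH, 4 Å MS, CH2Cl2, −20 °C
Reagents that add atoms: tert-butyl hydroperoxide, CC(C)(C)OO
Why: Sharpless asymmetric epoxidation of the E trisubstituted allylic alcohol; the D-(−)-tartrate ligand delivers oxygen to the face that gives the 2R,3R epoxy alcohol, and the cis relationship of the two methyl groups comes from the alkene geometry.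

Step 23
Reactants: 32 [(2R,3R)-2,3-dimethyloxiran-2-yl]methanol
Product: 33 (2S,3R)-2,3-dimethyloxirane-2-carboxylic acid
Conditions: RuCl3·xH2O (2 mol %), NaIO4, MeCN/EtOAc/H2O, rt
Reagents that add atoms: sodium periodate, [Na+].[O-]I(=O)(=O)=O; water, O
Why: RuO4 oxidation formed in situ takes the primary alcohol to the acid without touching the epoxide; the C2 descriptor changes from R to S only because the carboxyl group outranks C3.

Step 24
Reactants: 29 8R alcohol; 33 (2S,3R)-2,3-dimethyloxirane-2-carboxylic acid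
Product: 35 C8 epoxy ester, via mixed anhydride 34 (not isolated)
Conditions: 33, 2,4,6-trichlorobenzoyl chloride, Et3N, toluene, rt; then 29, DMAP, toluene, rt to 40 °C
Reagents that add atoms: none
Why: Yamaguchi esterification joins the hindered secondary alcohol to the α-quaternary acid through the mixed anhydride, with no change at C8 or in the epoxy acid.

Step 25
Reactants: 35 C8 epoxy ester
Product: 36 6,12-diol
Conditions: HF·pyridine, THF, 0 °C to rt
Reagents that add atoms: none
Why: Fluoride-mediated cleavage of both tert-butyldimethylsilyl ethers under mildly acidic conditions avoids acyl migration from O-8 and keeps the acetonide.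

Step 26
Reactants: 36 6,12-diol
Product: 38 trans-fused 12,6-lactone, via lactol 37 (not isolated)
Conditions: TEMPO (20 mol %), PhI(OAc)2, CH2Cl2, rt
Reagents that add atoms: none
Why: Oxoammonium oxidation takes the primary C12 alcohol to the aldehyde, which is trapped by the C6 hydroxyl as the lactol and oxidised on to the γ-lactone (oxidative lactonisation of a 1,4-diol).

Step 27
Reactants: 38 trans-fused 12,6-lactone
Product: 42 α-methylene lactone, via lithium enolate 39 (not isolated), via Mannich base 40 (not isolated), via ammonium iodide 41 (not isolated)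
Conditions: LiN(iPr)2, THF, −78 °C; CH2=NMe2+ I−, −78 to 0 °C; then MeI, MeOH, rt; then aq. NaHCO3, CH2Cl2
Reagents that add atoms: N,N-dimethylmethyleneiminium iodide, C=[N+](C)C.[I-]
Why: Aminomethylation of the lactone enolate with Eschenmoser's salt (the C8 ester has no α hydrogen), then N-methylation and base-induced elimination of trimethylamine, gives the exocyclic methylene.

Step 28
Reactants: 42 α-methylene lactone
Product: 43 1,10-diol (1S,10R)
Conditions: AcOH/H2O (4:1), 40 °C
Reagents that add atoms: none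
Why: Mild aqueous acid hydrolysis of the cis-fused acetonide; the glycidic ester epoxide is deactivated toward acid by its carbonyl group.

Step 29
Reactants: 43 1,10-diol
Product: 45 CNP0122107.1 (target; 1R,6R,7R,8R,10R; 2Z,4Z; ester 2S,3R), via mesylate 44 (not isolated)
Conditions: MsCl, Et3N, CH2Cl2, −20 °C; then DBU, 0 °C to rt
Reagents that add atoms: none
Why: Selective sulfonylation of the secondary C1 hydroxyl and intramolecular displacement by the tertiary C10 hydroxyl (3-exo-tet, Williamson-type epoxide closure) inverts C1 and retains C10, so the cis diol becomes the trans epoxide.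

**Compound list**

1 | 3-methylbut-2-enal | CC(C)=CC=O | starting material
2 | (E)-triethyl[(3-methylbuta-1,3-dien-1-yl)oxy]silane | C=C(C)/C=C/O[Si](CC)(CC)CC | intermediate
3 | 4,4-dimethoxycyclohexa-2,5-dien-1-one | COC1(OC)C=CC(=O)C=C1 | starting material
4 | cis-fused Diels–Alder adduct (C4 ketone, C5=C6, C7 dimethyl ketal, C1=C10, 2β-OSiEt3, H-3/H-8 α) | [C@@H]12CC(C)=C[C@H](O[Si](CC)(CC)CC)[C@@H]1C(=O)C=CC2(OC)OC | intermediate
5 | 4β-allylic alcohol, C7 dimethyl ketal | [C@@H]12CC(C)=C[C@H](O[Si](CC)(CC)CC)[C@@H]1[C@H](O)C=CC2(OC)OC | intermediate (not isolated)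
6 | 4β-hydroxy-Δ5-en-7-one | [C@@H]12CC(C)=C[C@H](O[Si](CC)(CC)CC)[C@@H]1[C@H](O)C=CC2=O | intermediate
7 | 4β-pivalate of 6 | [C@@H]12CC(C)=C[C@H](O[Si](CC)(CC)CC)[C@@H]1[C@H](OC(=O)C(C)(C)C)C=CC2=O | intermediate
8 | potassium C7–O, C7=C8 enolate of 7 | [K]OC1=C2CC(C)=C[C@H](O[Si](CC)(CC)CC)[C@@H]2[C@H](OC(=O)C(C)(C)C)C=C1 | intermediate (not isolated)
9 | 8α-hydroxy enone | O[C@@]12CC(C)=C[C@H](O[Si](CC)(CC)CC)[C@@H]1[C@H](OC(=O)C(C)(C)C)C=CC2=O | intermediate
10 | 1α,8α,10α-triol | O[C@@]12C[C@@](C)(O)[C@@H](O)[C@H](O[Si](CC)(CC)CC)[C@@H]1[C@H](OC(=O)C(C)(C)C)C=CC2=O | intermediate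
11 | 1,10-acetonide, 8α-OH | O[C@@]12C[C@@]3(C)OC(C)(C)O[C@H]3[C@H](O[Si](CC)(CC)CC)[C@@H]1[C@H](OC(=O)C(C)(C)C)C=CC2=O | intermediate
12 | 8-O-trimethylsilyl ether of 11 | C[Si](C)(C)O[C@@]12C[C@@]3(C)OC(C)(C)O[C@H]3[C@H](O[Si](CC)(CC)CC)[C@@H]1[C@H](OC(=O)C(C)(C)C)C=CC2=O | intermediate
13 | lithium C7–O, C6=C7 enolate | C[Si](C)(C)O[C@@]12C[C@@]3(C)OC(C)(C)O[C@H]3[C@H](O[Si](CC)(CC)CC)[C@@H]1[C@H](OC(=O)C(C)(C)C)CC=C2O[Li] | intermediate (not isolated)
14 | C7 enol triflate (C6=C7) | C[Si](C)(C)O[C@@]12C[C@@]3(C)OC(C)(C)O[C@H]3[C@H](O[Si](CC)(CC)CC)[C@@H]1[C@H](OC(=O)C(C)(C)C)CC=C2OS(=O)(=O)C(F)(F)F | intermediate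
15 | 7-vinyl-Δ6 diene | C[Si](C)(C)O[C@@]12C[C@@]3(C)OC(C)(C)O[C@H]3[C@H](O[Si](CC)(CC)CC)[C@@H]1[C@H](OC(=O)C(C)(C)C)CC=C2C=C | intermediate
16 | homoallylic B-alkyl-9-BBN (boron on C12) | C[Si](C)(C)O[C@@]12C[C@@]3(C)OC(C)(C)O[C@H]3[C@H](O[Si](CC)(CC)CC)[C@@H]1[C@H](OC(=O)C(C)(C)C)CC=C2CCB1C2CCCC1CCC2 | intermediate (not isolated)
17 | bis-borane (6α-BH2, H-7 α, C12–9-BBN) | C[Si](C)(C)O[C@@]12C[C@@]3(C)OC(C)(C)O[C@H]3[C@H](O[Si](CC)(CC)CC)[C@@H]1[C@H](OC(=O)C(C)(C)C)C[C@@H](B)[C@@H]2CCB1C2CCCC1CCC2 | intermediate (not isolated)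
18 | 6α,12-diol (7β-CH2CH2OH) | C[Si](C)(C)O[C@@]12C[C@@]3(C)OC(C)(C)O[C@H]3[C@H](O[Si](CC)(CC)CC)[C@@H]1[C@H](OC(=O)C(C)(C)C)C[C@@H](O)[C@@H]2CCO | intermediate
19 | 6,12-bis(tert-butyldimethylsilyl) ether | C[Si](C)(C)O[C@@]12C[C@@]3(C)OC(C)(C)O[C@H]3[C@H](O[Si](CC)(CC)CC)[C@@H]1[C@H](OC(=O)C(C)(C)C)C[C@@H](O[Si](C)(C)C(C)(C)C)[C@@H]2CCO[Si](C)(C)C(C)(C)C | intermediate
20 | 4β-alcohol | C[Si](C)(C)O[C@@]12C[C@@]3(C)OC(C)(C)O[C@H]3[C@H](O[Si](CC)(CC)CC)[C@@H]1[C@H](O)C[C@@H](O[Si](C)(C)C(C)(C)C)[C@@H]2CCO[Si](C)(C)C(C)(C)C | intermediate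
21 | C4 ketone | C[Si](C)(C)O[C@@]12C[C@@]3(C)OC(C)(C)O[C@H]3[C@H](O[Si](CC)(CC)CC)[C@@H]1C(=O)C[C@@H](O[Si](C)(C)C(C)(C)C)[C@@H]2CCO[Si](C)(C)C(C)(C)C | intermediate
22 | potassium C4–O, C4=C5 enolate | C[Si](C)(C)O[C@@]12C[C@@]3(C)OC(C)(C)O[C@H]3[C@H](O[Si](CC)(CC)CC)[C@@H]1C(O[K])=C[C@@H](O[Si](C)(C)C(C)(C)C)[C@@H]2CCO[Si](C)(C)C(C)(C)C | intermediate (not isolated)
23 | C4 enol triflate (C4=C5) | C[Si](C)(C)O[C@@]12C[C@@]3(C)OC(C)(C)O[C@H]3[C@H](O[Si](CC)(CC)CC)[C@@H]1C(OS(=O)(=O)C(F)(F)F)=C[C@@H](O[Si](C)(C)C(C)(C)C)[C@@H]2CCO[Si](C)(C)C(C)(C)C | intermediate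
24 | 4-methyl-Δ4 decalin (2-OSiEt3, 8-OSiMe3) | C[Si](C)(C)O[C@@]12C[C@@]3(C)OC(C)(C)O[C@H]3[C@H](O[Si](CC)(CC)CC)[C@@H]1C(C)=C[C@@H](O[Si](C)(C)C(C)(C)C)[C@@H]2CCO[Si](C)(C)C(C)(C)C | intermediate
25 | 2β,8α-diol | O[C@@]12C[C@@]3(C)OC(C)(C)O[C@H]3[C@H](O)[C@@H]1C(C)=C[C@@H](O[Si](C)(C)C(C)(C)C)[C@@H]2CCO[Si](C)(C)C(C)(C)C | intermediate
26 | cis-decalin precursor, (1S,2R,3S,6R,7S,8R,10R): C8–OH, C2–OMs, C1/C10 acetonide | O[C@@]12C[C@@]3(C)OC(C)(C)O[C@H]3[C@H](OS(C)(=O)=O)[C@@H]1C(C)=C[C@@H](O[Si](C)(C)C(C)(C)C)[C@@H]2CCO[Si](C)(C)C(C)(C)C | intermediate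
27 | potassium C8 alkoxide of 26 | [K]O[C@@]12C[C@@]3(C)OC(C)(C)O[C@H]3[C@H](OS(C)(=O)=O)[C@@H]1C(C)=C[C@@H](O[Si](C)(C)C(C)(C)C)[C@@H]2CCO[Si](C)(C)C(C)(C)C | intermediate (not isolated)
28 | (2Z,4Z)-cyclodeca-2,4-dien-8-one, (1S,6R,7S,10R), C1/C10 acetonide | O=C1C[C@@]2(C)OC(C)(C)O[C@H]2/C=C\C(C)=C/[C@@H](O[Si](C)(C)C(C)(C)C)[C@@H]1CCO[Si](C)(C)C(C)(C)C | intermediate
29 | 8R alcohol, (1S,6R,7R,8R,10R) | O[C@@H]1C[C@@]2(C)OC(C)(C)O[C@H]2/C=C\C(C)=C/[C@@H](O[Si](C)(C)C(C)(C)C)[C@@H]1CCO[Si](C)(C)C(C)(C)C | intermediate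
30 | tiglic acid, (E)-2-methylbut-2-enoic acid | C/C=C(\C)C(=O)O | starting material
31 | (E)-2-methylbut-2-en-1-ol | C/C=C(\C)CO | intermediate
32 | [(2R,3R)-2,3-dimethyloxiran-2-yl]methanol | OC[C@@]1(C)O[C@@H]1C | intermediate
33 | (2S,3R)-2,3-dimethyloxirane-2-carboxylic acid | OC(=O)[C@@]1(C)O[C@@H]1C | intermediate
34 | mixed anhydride of 33 with 2,4,6-trichlorobenzoic acid | O=C(OC(=O)c1c(Cl)cc(Cl)cc1Cl)[C@@]1(C)O[C@@H]1C | intermediate (not isolated)
35 | C8 (2S,3R)-epoxy ester (ring configuration as 29) | O=C(O[C@@H]1C[C@@]2(C)OC(C)(C)O[C@H]2/C=C\C(C)=C/[C@@H](O[Si](C)(C)C(C)(C)C)[C@@H]1CCO[Si](C)(C)C(C)(C)C)[C@@]1(C)O[C@@H]1C | intermediate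
36 | 6,12-diol of 35 | O=C(O[C@@H]1C[C@@]2(C)OC(C)(C)O[C@H]2/C=C\C(C)=C/[C@@H](O)[C@@H]1CCO)[C@@]1(C)O[C@@H]1C | intermediate
37 | C12 lactol | C1C(O)O[C@@H]2/C=C(C)\C=C/[C@@H]3OC(C)(C)O[C@]3(C)C[C@@H](OC(=O)[C@@]3(C)O[C@@H]3C)[C@@H]12 | intermediate (not isolated)
38 | trans-fused 12,6-lactone, C1/C10 acetonide | C1C(=O)O[C@@H]2/C=C(C)\C=C/[C@@H]3OC(C)(C)O[C@]3(C)C[C@@H](OC(=O)[C@@]3(C)O[C@@H]3C)[C@@H]12 | intermediate
39 | lithium enolate of lactone 38 | C1=C(O[Li])O[C@@H]2/C=C(C)\C=C/[C@@H]3OC(C)(C)O[C@]3(C)C[C@@H](OC(=O)[C@@]3(C)O[C@@H]3C)[C@@H]12 | intermediate (not isolated)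
40 | C11 dimethylaminomethyl lactone (Mannich base) | CN(C)CC1C(=O)O[C@@H]2/C=C(C)\C=C/[C@@H]3OC(C)(C)O[C@]3(C)C[C@@H](OC(=O)[C@@]3(C)O[C@@H]3C)[C@@H]12 | intermediate (not isolated)
41 | trimethylammonium iodide of 40 | C[N+](C)(C)CC1C(=O)O[C@@H]2/C=C(C)\C=C/[C@@H]3OC(C)(C)O[C@]3(C)C[C@@H](OC(=O)[C@@]3(C)O[C@@H]3C)[C@@H]12.[I-] | intermediate (not isolated)
42 | α-methylene lactone, C1/C10 acetonide | C=C1C(=O)O[C@@H]2/C=C(C)\C=C/[C@@H]3OC(C)(C)O[C@]3(C)C[C@@H](OC(=O)[C@@]3(C)O[C@@H]3C)[C@@H]12 | intermediate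
43 | 1,10-diol, (1S,10R) | C=C1C(=O)O[C@@H]2/C=C(C)\C=C/[C@H](O)[C@](C)(O)C[C@@H](OC(=O)[C@@]3(C)O[C@@H]3C)[C@@H]12 | intermediate
44 | C1 mesylate of 43 | C=C1C(=O)O[C@@H]2/C=C(C)\C=C/[C@H](OS(C)(=O)=O)[C@](C)(O)C[C@@H](OC(=O)[C@@]3(C)O[C@@H]3C)[C@@H]12 | intermediate (not isolated)
45 | CNP0122107.1, (1R,6R,7R,8R,10R,2Z,4Z)-1,10-epoxy-12,6-lactone 8-[(2S,3R)-2,3-dimethyloxirane-2-carboxylate] | C=C1C(=O)O[C@@H]2/C=C(C)\C=C/[C@H]3O[C@]3(C)C[C@@H](OC(=O)[C@@]3(C)O[C@@H]3C)[C@@H]12 | target

**Step count**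

Total: 29 steps. Longest linear sequence: 26 steps (steps 1–20 and 24–29, from 3-methylbut-2-enal); the epoxy acid takes 3 steps (21–23).

**Steps most likely to fail**

1. Step 19 (fragmentation). The alkoxide conditions may erode the product through C7 epimerisation and β-elimination of silanolate from the new β-silyloxy ketone, or the alkoxide may partition toward oxetane formation. Fallback: generate the alkoxide without a Brønsted base. Mesylate 26 is silylated at O-8 with N-(trimethylsilyl)imidazole to give the C8 trimethylsilyl ether mesylate F1. F1 is treated with CsF in DMF at 0 °C, where fluoride removes the silyl group and the transient alkoxide fragments as before (fluoride-triggered Grob fragmentation of a γ-silyloxy sulfonate). The route is rejoined at ketone 28.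

2. Step 20 (C8 reduction). Facial selectivity may be poor or reversed, because the conformation of the ten-membered ring rather than the Felkin arrangement may decide which ketone face is open. Fallback: if hydride delivery (for example NaBH4, MeOH, −40 °C) gives mainly the 8S alcohol F2, invert it. Mitsunobu reaction of F2 with 4-nitrobenzoic acid, PPh3 and DIAD gives the 8R 4-nitrobenzoate F3, and K2CO3 in MeOH releases alcohol 29, where the route is rejoined.

3. Step 29 (epoxide closure). The C1 sulfonate is allylic to the diene, so ionisation or SN2′ attack may outrun the 3-exo displacement. Fallback: avoid the sulfonate. Diol 43 is cyclodehydrated under Mitsunobu conditions (PPh3, DIAD, toluene, 0 °C to rt); the secondary allylic hydroxyl is activated as the oxyphosphonium ion and displaced by the tertiary C10 hydroxyl with inversion. This gives 45 directly and makes no new isolable compound.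

**Further compounds**

F1 | step 19 | C8 trimethylsilyl ether of mesylate 26 | C[Si](C)(C)O[C@@]12C[C@@]3(C)OC(C)(C)O[C@H]3[C@H](OS(C)(=O)=O)[C@@H]1C(C)=C[C@@H](O[Si](C)(C)C(C)(C)C)[C@@H]2CCO[Si](C)(C)C(C)(C)C
F2 | step 20 | 8S alcohol (C8 epimer of 29) | O[C@H]1C[C@@]2(C)OC(C)(C)O[C@H]2/C=C\C(C)=C/[C@@H](O[Si](C)(C)C(C)(C)C)[C@@H]1CCO[Si](C)(C)C(C)(C)C
F3 | step 20 | 8R 4-nitrobenzoate | O=C(O[C@@H]1C[C@@]2(C)OC(C)(C)O[C@H]2/C=C\C(C)=C/[C@@H](O[Si](C)(C)C(C)(C)C)[C@@H]1CCO[Si](C)(C)C(C)(C)C)c1ccc(cc1)[N+](=O)[O-]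
F0 | step 29 | none | none
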